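**Strategy.** The target is numbered as a 2-oxaspiro[4.5]deca-6,9-dien-8-one. Ring A (C5–C10) is closed at C5–C6, the bond from the spiro carbon to the vinylic CH beside C7–OMe, as the second, 6-endo Michael addition of a double Michael annulation. The step exploits that C5 lies between C1 and C4: with C1 as a lactone carbonyl tied to the C4 hydroxymethyl oxygen, C5 is an enolate carbon whose open face is fixed by the arylmethyl group on C4. The precursor is an α-methylene-β-arylmethyl butyrolactone and the lithium dienolate of 3-methoxybut-3-en-2-one. A glycolate syn-aldol, quinone methide etherification and Saegusa–Ito oxidation complete the tetrahydrofuran and dienone.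

Key step: step 7

Assumption: (R)-epichlorohydrin reacts with malonate by epoxide opening first, giving the (1S,5R) lactone 5; the ester-bearing carbon of 7 and 8 and the methoxy-bearing carbon of enolate 15 need no control because both become sp2. TBS = tert-butyldimethylsilyl, TIPS = triisopropylsilyl.

Step 1
Reactants: 1 4-bromo-2-methoxyphenol
Product: 2 1-(allyloxy)-4-bromo-2-methoxybenzene
Conditions: allyl bromide, K2CO3, acetone, reflux
Reagents that add atoms: allyl bromide C=CCBr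
Why: Williamson ether synthesis; the allyl ether should survive the Grignard, enolate, hydride and boron steps and is later removed by a zerovalent palladium catalyst without touching any silyl group.

Step 2
Reactants: 3 (R)-epichlorohydrin; 4 diethyl malonate
Product: 5 ethyl (1S,5R)-2-oxo-3-oxabicyclo[3.1.0]hexane-1-carboxylate
Conditions: NaOEt, EtOH, reflux
Reagents that add atoms: none
Why: Tandem alkylation–cyclopropanation–lactonisation: malonate opens the epoxide at CH2, the alkoxide re-forms an epoxide by chloride displacement, 3-exo-tet alkylation with inversion at the stereocenter closes the cyclopropane and the freed alkoxide lactonises, so the one stereocenter of 3 sets both ring-fusion carbons.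

Step 3
Reactants: 2 1-(allyloxy)-4-bromo-2-methoxybenzene; 5 ethyl (1S,5R)-2-oxo-3-oxabicyclo[3.1.0]hexane-1-carboxylate
Product: 7 ethyl (3S,4R)-4-[4-(allyloxy)-3-methoxybenzyl]-2-oxotetrahydrofuran-3-carboxylate, via arylmagnesium bromide 6 (not isolated)
Conditions: Mg, THF, 40 °C; then CuBr·SMe2 (10 mol %), 5, THF, −30 → 0 °C; aq NH4Cl
Reagents that add atoms: none
Why: Copper-catalysed homoconjugate opening of the doubly activated cyclopropane at its CH2 carbon by the aryl Grignard reagent; no bond to the ring-fusion CH changes, so it becomes C4 (R), and protonation of the malonate-type enolate should give the 3,4-trans ester.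

Step 4
Reactants: 7 ethyl (3S,4R)-4-[4-(allyloxy)-3-methoxybenzyl]-2-oxotetrahydrofuran-3-carboxylate
Product: 8 (3S,4R)-4-[4-(allyloxy)-3-methoxybenzyl]-2-oxotetrahydrofuran-3-carboxylic acid
Conditions: LiOH, THF–H2O, 0 → 23 °C; then 1 M HCl
Reagents that add atoms: lithium hydroxide [Li+].[OH-]
Why: Ester saponification; any ring-opened hydroxy diacid should relactonise on acidification and C4 is not touched.

Step 5
Reactants: 8 (3S,4R)-4-[4-(allyloxy)-3-methoxybenzyl]-2-oxotetrahydrofuran-3-carboxylic acid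
Product: 10 (R)-4-[4-(allyloxy)-3-methoxybenzyl]-3-methylenedihydrofuran-2(3H)-one, via Mannich base 9 (not isolated)
Conditions: 37% aq HCHO, Et2NH, 23 °C; then NaOAc, AcOH, 90 °C
Reagents that add atoms: formaldehyde C=O
Why: Decarboxylative Mannich methylenation of an α-carboxy lactone: aminomethylation at the α-carbon followed by loss of CO2 and diethylamine should give the exocyclic enoate, with C4 unchanged.

Step 6
Reactants: 11 3,3-dimethoxybutan-2-one
Product: 12 3-methoxybut-3-en-2-one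
Conditions: KHSO4 (cat.), 150 °C, distillation
Reagents that add atoms: none
Why: Acid-catalysed elimination of methanol from the ketal through its oxocarbenium ion should give the α-methoxy enone, which is removed by distillation.

Step 7
Reactants: 12 3-methoxybut-3-en-2-one; 10 (R)-4-[4-(allyloxy)-3-methoxybenzyl]-3-methylenedihydrofuran-2(3H)-one
Product: 16 (4R,5S)-4-[4-(allyloxy)-3-methoxybenzyl]-7-methoxy-2-oxaspiro[4.5]dec-6-ene-1,8-dione, via lithium dienolate 13 (not isolated), via lactone enolate 14 (not isolated), via spiro enolate 15 (not isolated)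
Conditions: LiN(iPr)2, THF, −78 °C; then 10, −78 → −20 °C; then PhS(Cl)=NtBu, −78 → 23 °C
Reagents that add atoms: none
Why: The kinetic cross-conjugated dienolate 13 adds through its CH2 terminus to the exocyclic methylene carbon of 10 (intermolecular Michael addition), which creates lactone enolate 14 with the α-methoxy enone five atoms away; the enolate carbon then attacks the enone β-carbon, and this second Michael addition forms the bond between the spiro carbon and the future vinylic CH of ring A. The closest known reaction type is the anionic double Michael (Michael-initiated ring closure) annulation of 2-oxido-dienes with acrylates. Ring A closes in the 6-endo-trig mode, the enone C=C lying inside the new ring. The spiro stereocenter is set in this closure by C4 of the butyrolactone: the planar lactone enolate should be attacked on the face anti to the adjacent arylmethyl group, as in trans-selective alkylations of β-substituted γ-butyrolactone enolates, which places the methoxy-bearing arm trans to that group, the arrangement that maps onto the target. The step needs the first bond at the methylene carbon and the second at the spiro carbon; this is secured because only the ketone-derived enolate exists at the start and the lactone enolate arises only after the first addition. The regiodefined enolate 15 left by ring closure is dehydrogenated in the same flask by the sulfinimidoyl chloride (sulfur transfer to the methoxy-bearing carbon, then syn-elimination toward the only β-CH2), so the C=C(OMe) unit appears without a regiochemical choice.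

Step 8
Reactants: 16 (4R,5S)-4-[4-(allyloxy)-3-methoxybenzyl]-7-methoxy-2-oxaspiro[4.5]dec-6-ene-1,8-dione
Product: 17 (4R,5S)-4-[4-(allyloxy)-3-methoxybenzyl]-7-methoxy-8-(TIPS-oxy)-2-oxaspiro[4.5]deca-6,8-dien-1-one
Conditions: TIPSOTf, Et3N, CH2Cl2, −78 → 0 °C
Reagents that add atoms: triisopropylsilyl triflate CC(C)[Si](OS(=O)(=O)C(F)(F)F)(C(C)C)C(C)C
Why: Soft enolisation/O-silylation; the enone has acidic hydrogens only at C9 and the lactone has no α-hydrogen, so a single cross-conjugated silyl dienol ether should form, which masks the ketone toward hydride and sets up the later Saegusa–Ito oxidation.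

Step 9
Reactants: 17 (4R,5S)-4-[4-(allyloxy)-3-methoxybenzyl]-7-methoxy-8-(TIPS-oxy)-2-oxaspiro[4.5]deca-6,8-dien-1-one
Product: 18 {(1S)-1-[(2R)-1-[4-(allyloxy)-3-methoxyphenyl]-3-hydroxypropan-2-yl]-3-methoxy-4-(TIPS-oxy)cyclohexa-2,4-dien-1-yl}methanol
Conditions: LiAlH4, THF, 0 °C
Reagents that add atoms: none
Why: Irreversible hydride reduction of the α-quaternary lactone to the 1,4-diol; the silyl dienol ether and allyl ether are inert and no stereocenter is touched.

Step 10
Reactants: 18 {(1S)-1-[(2R)-1-[4-(allyloxy)-3-methoxyphenyl]-3-hydroxypropan-2-yl]-3-methoxy-4-(TIPS-oxy)cyclohexa-2,4-dien-1-yl}methanol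
Product: 19 {(1S)-1-[(2R)-1-[4-(allyloxy)-3-methoxyphenyl]-3-(TBS-oxy)propan-2-yl]-3-methoxy-4-(TIPS-oxy)cyclohexa-2,4-dien-1-yl}methanol
Conditions: TBSCl (1.05 equiv), imidazole, CH2Cl2, −20 °C
Reagents that add atoms: tert-butyldimethylsilyl chloride CC(C)(C)[Si](C)(C)Cl
Why: Sterically controlled monosilylation; the hydroxymethyl on the tertiary CH should react well before the neopentyl hydroxymethyl on the quaternary ring carbon.

Step 11
Reactants: 19 {(1S)-1-[(2R)-1-[4-(allyloxy)-3-methoxyphenyl]-3-(TBS-oxy)propan-2-yl]-3-methoxy-4-(TIPS-oxy)cyclohexa-2,4-dien-1-yl}methanol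
Product: 20 (1S)-1-[(2R)-1-[4-(allyloxy)-3-methoxyphenyl]-3-(TBS-oxy)propan-2-yl]-3-methoxy-4-(TIPS-oxy)cyclohexa-2,4-diene-1-carbaldehyde
Conditions: SO3·pyridine, DMSO, iPr2NEt, CH2Cl2, 0 °C
Reagents that add atoms: none
Why: Parikh–Doering oxidation, non-acidic and mild enough for the silyl dienol ether; the aldehyde is non-enolisable, so the quaternary stereocenter cannot epimerise.

Step 12
Reactants: 21 (R)-4-benzyloxazolidin-2-one; 22 chloroacetyl chloride
Product: 23 (R)-4-benzyl-3-(2-chloroacetyl)oxazolidin-2-one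
Conditions: n-BuLi, THF, −78 °C; then 22
Reagents that add atoms: none
Why: N-acylation of the lithiated oxazolidinone by the acid chloride.

Step 13
Reactants: 24 dihydroconiferyl alcohol [4-(3-hydroxypropyl)-2-methoxyphenol]; 23 (R)-4-benzyl-3-(2-chloroacetyl)oxazolidin-2-one
Product: 25 (R)-4-benzyl-3-{2-[4-(3-hydroxypropyl)-2-methoxyphenoxy]acetyl}oxazolidin-2-one
Conditions: K2CO3, acetone, 50 °C
Reagents that add atoms: none
Why: Williamson etherification; only the phenol is deprotonated by carbonate and SN2 displacement at the α-chloro imide should outpace attack at the imide carbonyl.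

Step 14
Reactants: 25 (R)-4-benzyl-3-{2-[4-(3-hydroxypropyl)-2-methoxyphenoxy]acetyl}oxazolidin-2-one
Product: 26 (R)-4-benzyl-3-{2-[4-(3-(TBS-oxy)propyl)-2-methoxyphenoxy]acetyl}oxazolidin-2-one
Conditions: TBSCl, imidazole, DMF, 23 °C
Reagents that add atoms: tert-butyldimethylsilyl chloride CC(C)(C)[Si](C)(C)Cl
Why: Silylation of the only hydroxyl so that the boron enolisation in the next step meets no free alcohol.

Step 15
Reactants: 26 (R)-4-benzyl-3-{2-[4-(3-(TBS-oxy)propyl)-2-methoxyphenoxy]acetyl}oxazolidin-2-one; 20 (1S)-1-[(2R)-1-[4-(allyloxy)-3-methoxyphenyl]-3-(TBS-oxy)propan-2-yl]-3-methoxy-4-(TIPS-oxy)cyclohexa-2,4-diene-1-carbaldehyde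
Product: 28 (R)-4-benzyl-3-[(2R,3S)-3-{(1S)-1-[(2R)-1-[4-(allyloxy)-3-methoxyphenyl]-3-(TBS-oxy)propan-2-yl]-3-methoxy-4-(TIPS-oxy)cyclohexa-2,4-dien-1-yl}-3-hydroxy-2-[4-(3-(TBS-oxy)propyl)-2-methoxyphenoxy]propanoyl]oxazolidin-2-one, via boron enolate 27 (not isolated)
Conditions: Bu2BOTf, iPr2NEt, CH2Cl2, −78 → 0 °C; then 20, −78 → 0 °C; pH 7 buffer, MeOH
Reagents that add atoms: none
Why: Evans glycolate syn-aldol through the (Z)-dibutylboron enolate and a closed chair transition state; the (R)-benzyl auxiliary fixes the enolate face, so both new stereocenters (carbinol S; aryloxy carbon R as the imide, S after reduction) are reagent-controlled and syn, independent of the non-enolisable α-quaternary aldehyde.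

Step 16
Reactants: 28 the aldol adduct of step 15
Product: 29 (1S,2S)-1-{(1S)-1-[(2R)-1-[4-(allyloxy)-3-methoxyphenyl]-3-(TBS-oxy)propan-2-yl]-3-methoxy-4-(TIPS-oxy)cyclohexa-2,4-dien-1-yl}-2-[4-(3-(TBS-oxy)propyl)-2-methoxyphenoxy]propane-1,3-diol
Conditions: LiBH4, MeOH (1 equiv), THF, 0 °C
Reagents that add atoms: none
Why: Reductive cleavage of the N-acyl oxazolidinone to the primary alcohol; no stereocenter is touched and the silyl dienol ether is inert to borohydride.

Step 17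
Reactants: 29 the diol of step 16
Product: 30 (1S,2S)-1-{(1S)-1-[(2R)-1-(4-hydroxy-3-methoxyphenyl)-3-(TBS-oxy)propan-2-yl]-3-methoxy-4-(TIPS-oxy)cyclohexa-2,4-dien-1-yl}-2-[4-(3-(TBS-oxy)propyl)-2-methoxyphenoxy]propane-1,3-diol
Conditions: Pd(PPh3)4 (5 mol %), morpholine, THF, 23 °C
Reagents that add atoms: none
Why: Allyl transfer from the aryl ether to morpholine through a π-allylpalladium complex (Tsuji–Trost deallylation) frees only the ring B phenol under neutral conditions that leave all three silyl groups in place.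

Step 18
Reactants: 30 the phenol of step 17
Product: 32 (1S,3S,4R,5S)-4-[(TBS-oxy)methyl]-3-(4-hydroxy-3-methoxyphenyl)-1-{(1S)-2-hydroxy-1-[4-(3-(TBS-oxy)propyl)-2-methoxyphenoxy]ethyl}-7-methoxy-8-(TIPS-oxy)-2-oxaspiro[4.5]deca-6,8-diene, via quinone methide 31 (not isolated)
Conditions: Ag2O, CH2Cl2, 23 °C, dark
Reagents that add atoms: none
Why: Biomimetic quinone methide etherification: Ag2O oxidises the only free phenol to the para-quinone methide and the secondary hydroxyl adds to its exocyclic carbon in a 5-exo oxa-1,6-addition that rearomatises ring B; the benzylic stereocenter should form with the aryl group trans to the adjacent CH2OTBS group, which is both the less strained transition state and the thermodynamic arrangement.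

Step 19
Reactants: 32 the spiro tetrahydrofuran of step 18
Product: 33 (1S,3S,4R,5S)-4-[(TBS-oxy)methyl]-3-(4-hydroxy-3-methoxyphenyl)-1-{(1S)-2-hydroxy-1-[4-(3-(TBS-oxy)propyl)-2-methoxyphenoxy]ethyl}-7-methoxy-2-oxaspiro[4.5]deca-6,9-dien-8-one
Conditions: Pd(OAc)2 (1.2 equiv), MeCN–CH2Cl2, 23 → 40 °C
Reagents that add atoms: none
Why: Saegusa–Ito oxidation: palladation of the silyl dienol ether at C9 and β-hydride elimination from C10 should give the cross-conjugated dienone; it is done only after the C1 oxygen is an ether, so retro-aldol fragmentation of a free carbinol next to the dienone cannot occur.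

Step 20
Reactants: 33 the bis-TBS dienone of step 19
Product: 34 (1S,3S,4R,5S)-3-(4-hydroxy-3-methoxyphenyl)-4-(hydroxymethyl)-1-{(1S)-2-hydroxy-1-[4-(3-hydroxypropyl)-2-methoxyphenoxy]ethyl}-7-methoxy-2-oxaspiro[4.5]deca-6,9-dien-8-one (CNP0252711.1)
Conditions: Bu4NF, AcOH (1:1), THF, 0 → 23 °C
Reagents that add atoms: none
Why: Fluoride cleavage of the two primary TBS ethers; buffering with acetic acid keeps the medium near neutral because the spirodienone is sensitive to both acid and phenoxide-forming base.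

**Compound list**

1 | 4-bromo-2-methoxyphenol | COc1cc(Br)ccc1O | starting material
2 | 1-(allyloxy)-4-bromo-2-methoxybenzene | C=CCOc1ccc(Br)cc1OC | intermediate
3 | (R)-epichlorohydrin | ClC[C@H]1CO1 | starting material
4 | diethyl malonate | CCOC(=O)CC(=O)OCC | starting material
5 | ethyl (1S,5R)-2-oxo-3-oxabicyclo[3.1.0]hexane-1-carboxylate | O=C1OC[C@@H]2C[C@]12C(=O)OCC | intermediate
6 | [4-(allyloxy)-3-methoxyphenyl]magnesium bromide | C=CCOc1ccc([Mg]Br)cc1OC | intermediate
7 | ethyl (3S,4R)-4-[4-(allyloxy)-3-methoxybenzyl]-2-oxotetrahydrofuran-3-carboxylate (3,4-trans) | CCOC(=O)[C@H]1C(=O)OC[C@@H]1Cc1ccc(OCC=C)c(OC)c1 | intermediate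
8 | (3S,4R)-4-[4-(allyloxy)-3-methoxybenzyl]-2-oxotetrahydrofuran-3-carboxylic acid | OC(=O)[C@H]1C(=O)OC[C@@H]1Cc1ccc(OCC=C)c(OC)c1 | intermediate
9 | (4R)-4-[4-(allyloxy)-3-methoxybenzyl]-3-[(diethylamino)methyl]-2-oxotetrahydrofuran-3-carboxylic acid (Mannich base, C3 not assigned) | CCN(CC)CC1(C(O)=O)C(=O)OC[C@@H]1Cc1ccc(OCC=C)c(OC)c1 | intermediate
10 | (R)-4-[4-(allyloxy)-3-methoxybenzyl]-3-methylenedihydrofuran-2(3H)-one | C=C1C(=O)OC[C@@H]1Cc1ccc(OCC=C)c(OC)c1 | intermediate
11 | 3,3-dimethoxybutan-2-one | CC(=O)C(C)(OC)OC | starting material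
12 | 3-methoxybut-3-en-2-one | CC(=O)C(OC)=C | intermediate
13 | lithium 3-methoxybuta-1,3-dien-2-olate | C=C(O[Li])C(OC)=C | intermediate
14 | lithium (R)-4-[4-(allyloxy)-3-methoxybenzyl]-3-(4-methoxy-3-oxopent-4-en-1-yl)-4,5-dihydrofuran-2-olate | C=C(OC)C(=O)CCC1=C(O[Li])OC[C@@H]1Cc1ccc(OCC=C)c(OC)c1 | intermediate
15 | lithium (4R,5R)-4-[4-(allyloxy)-3-methoxybenzyl]-7-methoxy-1-oxo-2-oxaspiro[4.5]dec-7-en-8-olate | COC1=C(O[Li])CC[C@@]2(C1)[C@@H](Cc1ccc(OCC=C)c(OC)c1)COC2=O | intermediate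
16 | (4R,5S)-4-[4-(allyloxy)-3-methoxybenzyl]-7-methoxy-2-oxaspiro[4.5]dec-6-ene-1,8-dione | COC1=C[C@]2(CCC1=O)[C@@H](Cc1ccc(OCC=C)c(OC)c1)COC2=O | intermediate
17 | (4R,5S)-4-[4-(allyloxy)-3-methoxybenzyl]-7-methoxy-8-(TIPS-oxy)-2-oxaspiro[4.5]deca-6,8-dien-1-one | COC1=C[C@]2(CC=C1O[Si](C(C)C)(C(C)C)C(C)C)[C@@H](Cc1ccc(OCC=C)c(OC)c1)COC2=O | intermediate
18 | {(1S)-1-[(2R)-1-[4-(allyloxy)-3-methoxyphenyl]-3-hydroxypropan-2-yl]-3-methoxy-4-(TIPS-oxy)cyclohexa-2,4-dien-1-yl}methanol | COC1=C[C@](CO)(CC=C1O[Si](C(C)C)(C(C)C)C(C)C)[C@@H](Cc1ccc(OCC=C)c(OC)c1)CO | intermediate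
19 | {(1S)-1-[(2R)-1-[4-(allyloxy)-3-methoxyphenyl]-3-(TBS-oxy)propan-2-yl]-3-methoxy-4-(TIPS-oxy)cyclohexa-2,4-dien-1-yl}methanol | COC1=C[C@](CO)(CC=C1O[Si](C(C)C)(C(C)C)C(C)C)[C@@H](Cc1ccc(OCC=C)c(OC)c1)CO[Si](C)(C)C(C)(C)C | intermediate
20 | (1S)-1-[(2R)-1-[4-(allyloxy)-3-methoxyphenyl]-3-(TBS-oxy)propan-2-yl]-3-methoxy-4-(TIPS-oxy)cyclohexa-2,4-diene-1-carbaldehyde | COC1=C[C@](C=O)(CC=C1O[Si](C(C)C)(C(C)C)C(C)C)[C@@H](Cc1ccc(OCC=C)c(OC)c1)CO[Si](C)(C)C(C)(C)C | intermediate
21 | (R)-4-benzyloxazolidin-2-one | O=C1N[C@H](Cc2ccccc2)CO1 | starting material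
22 | chloroacetyl chloride | ClCC(Cl)=O | starting material
23 | (R)-4-benzyl-3-(2-chloroacetyl)oxazolidin-2-one | ClCC(=O)N1[C@H](Cc2ccccc2)COC1=O | intermediate
24 | dihydroconiferyl alcohol [4-(3-hydroxypropyl)-2-methoxyphenol] | COc1cc(CCCO)ccc1O | starting material
25 | (R)-4-benzyl-3-{2-[4-(3-hydroxypropyl)-2-methoxyphenoxy]acetyl}oxazolidin-2-one | COc1cc(CCCO)ccc1OCC(=O)N1[C@H](Cc2ccccc2)COC1=O | intermediate
26 | (R)-4-benzyl-3-{2-[4-(3-(TBS-oxy)propyl)-2-methoxyphenoxy]acetyl}oxazolidin-2-one | COc1cc(CCCO[Si](C)(C)C(C)(C)C)ccc1OCC(=O)N1[C@H](Cc2ccccc2)COC1=O | intermediate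
27 | (Z)-dibutylboron enolate of 26 | CCCCB(CCCC)O/C(=C\Oc1ccc(CCCO[Si](C)(C)C(C)(C)C)cc1OC)N1[C@H](Cc2ccccc2)COC1=O | intermediate
28 | syn-aldol adduct: (R)-4-benzyl-3-[(2R,3S)-3-{(1S)-cyclohexadienyl}-3-hydroxy-2-(aryloxy)propanoyl]oxazolidin-2-one as named in step 15 | COC1=C[C@](CC=C1O[Si](C(C)C)(C(C)C)C(C)C)([C@@H](Cc1ccc(OCC=C)c(OC)c1)CO[Si](C)(C)C(C)(C)C)[C@H](O)[C@@H](Oc1ccc(CCCO[Si](C)(C)C(C)(C)C)cc1OC)C(=O)N1[C@H](Cc2ccccc2)COC1=O | intermediate
29 | (1S,2S)-1-{(1S)-1-[(2R)-1-[4-(allyloxy)-3-methoxyphenyl]-3-(TBS-oxy)propan-2-yl]-3-methoxy-4-(TIPS-oxy)cyclohexa-2,4-dien-1-yl}-2-[4-(3-(TBS-oxy)propyl)-2-methoxyphenoxy]propane-1,3-diol | COC1=C[C@](CC=C1O[Si](C(C)C)(C(C)C)C(C)C)([C@@H](Cc1ccc(OCC=C)c(OC)c1)CO[Si](C)(C)C(C)(C)C)[C@H](O)[C@@H](Oc1ccc(CCCO[Si](C)(C)C(C)(C)C)cc1OC)CO | intermediate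
30 | the same diol with the ring B allyl ether replaced by a free phenol (4-hydroxy-3-methoxyphenyl) | COC1=C[C@](CC=C1O[Si](C(C)C)(C(C)C)C(C)C)([C@@H](Cc1ccc(O)c(OC)c1)CO[Si](C)(C)C(C)(C)C)[C@H](O)[C@@H](Oc1ccc(CCCO[Si](C)(C)C(C)(C)C)cc1OC)CO | intermediate
31 | para-quinone methide of 30 (ring B as 4-alkylidene-2-methoxycyclohexa-2,5-dienone) | COC1=C[C@](CC=C1O[Si](C(C)C)(C(C)C)C(C)C)([C@@H](C=C1C=CC(=O)C(OC)=C1)CO[Si](C)(C)C(C)(C)C)[C@H](O)[C@@H](Oc1ccc(CCCO[Si](C)(C)C(C)(C)C)cc1OC)CO | intermediate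
32 | (1S,3S,4R,5S)-4-[(TBS-oxy)methyl]-3-(4-hydroxy-3-methoxyphenyl)-1-{(1S)-2-hydroxy-1-[4-(3-(TBS-oxy)propyl)-2-methoxyphenoxy]ethyl}-7-methoxy-8-(TIPS-oxy)-2-oxaspiro[4.5]deca-6,8-diene | COC1=C[C@]2(CC=C1O[Si](C(C)C)(C(C)C)C(C)C)[C@H](CO[Si](C)(C)C(C)(C)C)[C@@H](c1ccc(O)c(OC)c1)O[C@@H]2[C@H](CO)Oc1ccc(CCCO[Si](C)(C)C(C)(C)C)cc1OC | intermediate
33 | (1S,3S,4R,5S)-4-[(TBS-oxy)methyl]-3-(4-hydroxy-3-methoxyphenyl)-1-{(1S)-2-hydroxy-1-[4-(3-(TBS-oxy)propyl)-2-methoxyphenoxy]ethyl}-7-methoxy-2-oxaspiro[4.5]deca-6,9-dien-8-one | COC1=C[C@]2(C=CC1=O)[C@H](CO[Si](C)(C)C(C)(C)C)[C@@H](c1ccc(O)c(OC)c1)O[C@@H]2[C@H](CO)Oc1ccc(CCCO[Si](C)(C)C(C)(C)C)cc1OC | intermediate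
34 | (1S,3S,4R,5S)-3-(4-hydroxy-3-methoxyphenyl)-4-(hydroxymethyl)-1-{(1S)-2-hydroxy-1-[4-(3-hydroxypropyl)-2-methoxyphenoxy]ethyl}-7-methoxy-2-oxaspiro[4.5]deca-6,9-dien-8-one | COC1=C[C@]2(C=CC1=O)[C@H](CO)[C@@H](c1ccc(O)c(OC)c1)O[C@@H]2[C@H](CO)Oc1ccc(CCCO)cc1OC | target

**Count.** Total steps: 20. Longest linear sequence: 15 steps (3 → 5 → 7 → 8 → 10 → 16 → 17 → 18 → 19 → 20 → 28 → 29 → 30 → 32 → 33 → 34; steps 2–5, 7–11, 15–20).

**Steps most likely to fail**

1. Step 7 (key step). What may go wrong: anionic oligomerisation of enone 12 or dienolate 13 before addition, arrest after the first Michael addition, or loss of facial control in the ring closure. Fallback, a (5+1) double Michael in which the lactone is the donor twice: setting out from ester 7, dealkoxycarbonylation (LiCl, wet DMSO, 150 °C) should give (R)-4-[4-(allyloxy)-3-methoxybenzyl]dihydrofuran-2(3H)-one F1. 1-Methoxyvinyllithium F2 (methyl vinyl ether, t-BuLi) adds to acrolein to give 2-methoxypenta-1,4-dien-3-ol F3, which MnO2 oxidises to 2-methoxypenta-1,4-dien-3-one F4. The lithium enolate of F1 (LiN(iPr)2, −78 °C) adds to the unsubstituted vinyl group of F4 to give (3R,4R)-4-[4-(allyloxy)-3-methoxybenzyl]-3-(4-methoxy-3-oxopent-4-en-1-yl)dihydrofuran-2(3H)-one F5. KOtBu in t-BuOH–THF then closes ring A by Michael addition of the lactone enolate to the methoxy enone, again anti to the arylmethyl group, giving (4R,5R)-4-[4-(allyloxy)-3-methoxybenzyl]-7-methoxy-2-oxaspiro[4.5]decane-1,8-dione F6. Thermodynamic silylation (Me3SiCl, Et3N, DMF, 80 °C) toward the methoxy-bearing carbon gives the trimethylsilyl enol ether F7, and Saegusa–Ito oxidation (Pd(OAc)2) comes back to the route at enone 16.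

2. Step 18. What may go wrong: slow oxidation of the guaiacyl phenol on the silver oxide surface, tautomerisation of the quinone methide to the styrene before the hydroxyl adds, or re-oxidation of the product phenol. Fallback, reversing the order and using a soluble oxidant once the silyl dienol ether is gone: setting out from phenol 30, Saegusa–Ito oxidation (Pd(OAc)2, MeCN) first gives (1S,2S)-1-{(1S)-1-[(2R)-1-(4-hydroxy-3-methoxyphenyl)-3-(TBS-oxy)propan-2-yl]-3-methoxy-4-oxocyclohexa-2,5-dien-1-yl}-2-[4-(3-(TBS-oxy)propyl)-2-methoxyphenoxy]propane-1,3-diol F8, kept under neutral conditions. DDQ (1 equiv, CH2Cl2–pH 7 buffer, 0 °C) then oxidises only the free phenol to the quinone methide of F8, F9, whose 5-exo etherification comes back to the route at 33.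

3. Step 10. What may go wrong: poor discrimination between the two primary hydroxyls, with silylation at the neopentyl site or at both. Fallback, opening the lactone at the acyl carbon instead of reducing it: setting out from lactone 17, aminolysis with MeNH(OMe)·HCl and i-PrMgCl (THF, −20 °C) gives (1S)-1-[(2R)-1-[4-(allyloxy)-3-methoxyphenyl]-3-hydroxypropan-2-yl]-N,3-dimethoxy-N-methyl-4-(TIPS-oxy)cyclohexa-2,4-diene-1-carboxamide F10. Immediate silylation (TBSOTf, 2,6-lutidine) gives its TBS ether F11, and reduction with iBu2AlH (−78 °C) comes back to the route at aldehyde 20.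

**Further compounds**

F1 | step 7 | (R)-4-[4-(allyloxy)-3-methoxybenzyl]dihydrofuran-2(3H)-one | O=C1C[C@@H](Cc2ccc(OCC=C)c(OC)c2)CO1
F2 | step 7 | 1-methoxyvinyllithium | C=C(OC)[Li]
F3 | step 7 | 2-methoxypenta-1,4-dien-3-ol (racemic) | C=CC(O)C(OC)=C
F4 | step 7 | 2-methoxypenta-1,4-dien-3-one | C=CC(=O)C(OC)=C
F5 | step 7 | (3R,4R)-4-[4-(allyloxy)-3-methoxybenzyl]-3-(4-methoxy-3-oxopent-4-en-1-yl)dihydrofuran-2(3H)-one | C=C(OC)C(=O)CC[C@H]1C(=O)OC[C@@H]1Cc1ccc(OCC=C)c(OC)c1
F6 | step 7 | (4R,5R)-4-[4-(allyloxy)-3-methoxybenzyl]-7-methoxy-2-oxaspiro[4.5]decane-1,8-dione (C7 epimers) | COC1C[C@]2(CCC1=O)[C@@H](Cc1ccc(OCC=C)c(OC)c1)COC2=O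
F7 | step 7 | (4R,5R)-4-[4-(allyloxy)-3-methoxybenzyl]-7-methoxy-8-(trimethylsilyloxy)-2-oxaspiro[4.5]dec-7-en-1-one | COC1=C(O[Si](C)(C)C)CC[C@@]2(C1)[C@@H](Cc1ccc(OCC=C)c(OC)c1)COC2=O
F8 | step 18 | (1S,2S)-1-{(1S)-1-[(2R)-1-(4-hydroxy-3-methoxyphenyl)-3-(TBS-oxy)propan-2-yl]-3-methoxy-4-oxocyclohexa-2,5-dien-1-yl}-2-[4-(3-(TBS-oxy)propyl)-2-methoxyphenoxy]propane-1,3-diol | COC1=C[C@](C=CC1=O)([C@@H](Cc1ccc(O)c(OC)c1)CO[Si](C)(C)C(C)(C)C)[C@H](O)[C@@H](Oc1ccc(CCCO[Si](C)(C)C(C)(C)C)cc1OC)CO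
F9 | step 18 | para-quinone methide of F8 | COC1=C[C@](C=CC1=O)([C@@H](C=C1C=CC(=O)C(OC)=C1)CO[Si](C)(C)C(C)(C)C)[C@H](O)[C@@H](Oc1ccc(CCCO[Si](C)(C)C(C)(C)C)cc1OC)CO
F10 | step 10 | (1S)-1-[(2R)-1-[4-(allyloxy)-3-methoxyphenyl]-3-hydroxypropan-2-yl]-N,3-dimethoxy-N-methyl-4-(TIPS-oxy)cyclohexa-2,4-diene-1-carboxamide | COC1=C[C@](C(=O)N(C)OC)(CC=C1O[Si](C(C)C)(C(C)C)C(C)C)[C@@H](Cc1ccc(OCC=C)c(OC)c1)CO
F11 | step 10 | (1S)-1-[(2R)-1-[4-(allyloxy)-3-methoxyphenyl]-3-(TBS-oxy)propan-2-yl]-N,3-dimethoxy-N-methyl-4-(TIPS-oxy)cyclohexa-2,4-diene-1-carboxamide | COC1=C[C@](C(=O)N(C)OC)(CC=C1O[Si](C(C)C)(C(C)C)C(C)C)[C@@H](Cc1ccc(OCC=C)c(OC)c1)CO[Si](C)(C)C(C)(C)C
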